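**Two constants.** Take two rate constants: kB, for starting material meeting partner, and kD, for starting material meeting second reagent. The runs lose starting material fast and give more target with more partner, so assume target comes by the partner route. Divide one route's rate by the other's and both starting material and time drop out: W = σ × [second reagent]/[partner], where σ = kD/kB is the selectivity factor and W is the waste ratio.

| flask | starting material | partner | second reagent | remark | time |
|---|---|---|---|---|---|
| north | 10 mM | 4 equiv | 0.95 equiv | run made earlier |  |
| south-west | 10 mM | 2.7 equiv | 0.95 equiv | run made earlier |  |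
| south | 10 mM | 6 equiv | 0.95 equiv | run made earlier |  |
| north-west | 5 mM | 4 equiv | 0.95 equiv | run made earlier |  |
| alpha | 10 mM | 4.00 equiv (fed, over 20 h) | 0.950 equiv | all else is in the flask from the start; the feed brings no volume worth counting | 50 h |
| gamma | 10 mM | 4.00 equiv | 0.950 equiv | everything together at the start | 50 h |
| eta | 10 mM | 4.00 equiv | 0.950 equiv (fed, over 20 h) | all else is in the flask from the start; the feed brings no volume worth counting | 50 h |

| run | time / h | target / % | starting material / % |
|---|---|---|---|
| north | 6.00 | 11.4 | 16.3 |
| north | 12.0 | 15.8 | 3.9 |
| north | 20.0 | 19.5 | 0.5 |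
| north | 25.0 | 19.0 | 1.0 |
| north | 30.0 | 19.7 | 0.5 |
| south-west | 2.50 | 5.5 | 41.9 |
| south-west | 8.00 | 11.6 | 14.0 |
| south-west | 15.0 | 12.4 | 5.9 |
| south-west | 20.0 | 16.6 | 1.7 |
| south-west | 30.0 | 16.5 | 0.7 |
| south | 2.50 | 11.8 | 32.5 |
| south | 5.00 | 15.0 | 12.7 |
| south | 8.00 | 19.5 | 5.6 |
| south | 15.0 | 21.4 | 0.8 |
| south | 30.0 | 24.3 | 0 |
| north-west | 2.50 | 5.5 | 58.7 |
| north-west | 8.00 | 9.6 | 23.0 |
| north-west | 15.0 | 14.0 | 11.1 |
| north-west | 20.0 | 14.4 | 7.7 |
| north-west | 30.0 | 14.4 | 2.5 |

(each reading ± 1 percentage point)

- the flask that comes out highest in amount of target, in percent of the starting material charged, or "all alike" when all lie within 1.5 percentage points (alpha / gamma / eta / all alike)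
- target at the end, in percent of the starting material charged, alpha
- target at the end, in percent of the starting material charged, gamma
- target at the end, in percent of the starting material charged, eta



**Reading σ.** Over a short stretch, ln(charge/left) is the sum of each route's rate times time. At 2.50 h, south-west gives 0.870 and south gives 1.12, which is more. Both were charged with the same equivalents of reagent, so you put the difference down to the extra partner, and from it kB reads 0.00308 mM⁻¹ h⁻¹. Scaled back to south-west's partner, the partner route accounts for 0.208 of south-west's 0.870 and the reagent route for 0.662. Time cancels in their ratio, and multiplying by the charges of partner over reagent makes σ read 9.05. This is a reading with scatter, and it counts the reagent at its charge.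

**Your reckoning.** Gamma repeats north, with W = 2.15 at the start, so you expect north's last reading, 19.7%. Alpha starts without partner, so you place it lowest. Eta starts without reagent, and its feed of 0.475 mM h⁻¹ is less than the starting partner route, 1.23 mM h⁻¹. Setting eta's reagent route equal to the feed, with starting material and partner at their charges, gives W near 0.386. The partner route's share in eta is then 72.2%, against 31.7% in gamma at the start. Scaling north's last reading by these shares gives an estimate of about 44.8% for eta.

**The forecast.** It names eta, with alpha 10.5%, gamma 19.5% and eta 25%, on the ground that “starting material meets the full partner charge without the waste burst”. Your order is the same, but your eta stands higher.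

**The flask.** Eta gives 38.6%, more than gamma's 19.7% and alpha's 8.34%.

    target ⇌ isomer of the product (K = 1.00, k = 1.80 × 10⁻⁴ s⁻¹)
    second reagent + intermediate → target (k = 0.0330 M⁻¹ s⁻¹)
    starting material + partner → intermediate (k = 0.00100 M⁻¹ s⁻¹)
    starting material + second reagent → side product (k = 0.0110 M⁻¹ s⁻¹)

**σ again.** Averaged over the first 20 h of eta, partner stood at 34.1 mM and second reagent at 0.877 mM. With these means W reads 0.233, a reagent-route share of 18.9%. Side product in eta stands at 17.1% after 50.0 h.

The runs are calculated from invented constants, noise included.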